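**Retrosynthetic overview**
1. Last cut: the CH2 bridge between pyranone C-3 and chroman C-6. It is made by a Mannich/methide Friedel–Crafts union of pyranone 20 with chromanol 16, the carbon coming from Eschenmoser's salt.
2. Chromanol: the C-3 hydroxyl comes from a C-3 boron group by stereoretentive oxidation. The dihydropyran ring comes from an asymmetric oxa-[4+2] cycloaddition of an acylphloroglucinol ortho-quinone methide with a 2-methylprop-1-enylboron partner.
3. Enabling feature: ring oxygen O-1 sits on aromatic C-8a, ortho to C-4a, which carries the benzylic C-4 methylene, so O-1–C-8a=C-4a–C-4 is a latent ortho-quinone methide (1-oxadiene). C-2 carries two methyl groups, which fixes the polarity of the C-2/C-3 alkene partner. A benzyl ether on the other oxygen flanking C-4a (the later 5-OH) forces closure through the oxygen next to the acyl group.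
4. Quinone methide precursor: the salicyl alcohol obtained by formylation and reduction of the 4-O-benzyl acylphloroglucinol, which has two equivalent free ring positions. That compound comes from phloroglucinol and (S)-2-methylbutanoic acid, the source of the side-chain stereocentre.
5. Ring order: benzene ring (purchased), then the dihydropyran ring (key step). The pyranone ring is built separately (dianion acylation, lactonisation) and joined last.

Key step: step 7

Assumption: the sense of induction of the chiral phosphoric acid in step 7 cannot be predicted with certainty. The route is written for whichever TRIP enantiomer favours the (3S) adduct in a test run. The C-3 epimers are diastereomers (fixed (S) side-chain centre) and should be separable.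

**Route**

Step 1
Reactants: 1 (S)-2-methylbutanoic acid
Product: 2 (S)-2-methylbutanoyl chloride
Conditions: (COCl)2, cat. DMF, CH2Cl2, 0 °C → rt; used as a solution
Reagents that add atoms: oxalyl chloride, ClC(=O)C(=O)Cl
Why: Acid chloride formation through the catalytic Vilsmeier-type chloroiminium species under neutral, cold conditions should leave the α-stereocentre untouched.

Step 2
Reactants: 3 phloroglucinol; 2 (S)-2-methylbutanoyl chloride
Product: 4 (2S)-2-methyl-1-(2,4,6-trihydroxyphenyl)butan-1-one
Conditions: AlCl3 (3.5 equiv), PhNO2–CH2Cl2, 0 °C → rt; aq. HCl work-up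
Reagents that add atoms: none
Why: Friedel–Crafts C-acylation of phloroglucinol stops at the mono-ketone because the acyl group deactivates the ring, and the α-centre should be carried over because the carbonyl is held as an aluminium chelate that enolises slowly.

Step 3
Reactants: 4 (2S)-2-methyl-1-(2,4,6-trihydroxyphenyl)butan-1-one
Product: 5 (2S)-1-[4-(benzyloxy)-2,6-dihydroxyphenyl]-2-methylbutan-1-one
Conditions: BnBr (1.0 equiv), K2CO3 (1.0 equiv), DMF, 0 °C → rt
Reagents that add atoms: benzyl bromide, BrCc1ccccc1
Why: Williamson etherification should take the most acidic, non-chelated 4-OH (para to the acyl group) while the two ketone-bonded hydroxy groups stay free, leaving two equivalent ring positions.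

Step 4
Reactants: 5 (2S)-1-[4-(benzyloxy)-2,6-dihydroxyphenyl]-2-methylbutan-1-one
Product: 7 6-(benzyloxy)-2,4-dihydroxy-3-[(2S)-2-methylbutanoyl]benzaldehyde, via aryl iminium chloride 6 (not isolated)
Conditions: POCl3 (1.2 equiv), DMF (2 equiv), EtOAc, 0 °C → rt; then H2O, 40 °C
Reagents that add atoms: N,N-dimethylformamide, CN(C)C=O; water, O
Why: Vilsmeier–Haack formylation should occur at either of the two equivalent electron-rich positions, the first formyl group deactivating the ring against a second, and hydrolysis of the iminium salt gives the aldehyde.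

Step 5
Reactants: 7 6-(benzyloxy)-2,4-dihydroxy-3-[(2S)-2-methylbutanoyl]benzaldehyde
Product: 8 (2S)-1-[4-(benzyloxy)-2,6-dihydroxy-3-(hydroxymethyl)phenyl]-2-methylbutan-1-one
Conditions: NaBH4, THF–EtOH, −20 °C; acetone quench, pH 7 buffer; used crude
Reagents that add atoms: none
Why: Chemoselective hydride reduction of the aldehyde (the hindered, doubly chelated aryl ketone reacts far more slowly) with a cold, non-acidic quench should keep the salicyl alcohol from ionising while hydride is still present.

Step 6
Reactants: 9 (2-methylprop-1-en-1-yl)boronic acid; 10 naphthalene-1,8-diamine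
Product: 11 2-(2-methylprop-1-en-1-yl)-2,3-dihydro-1H-naphtho[1,8-de][1,3,2]diazaborinine
Conditions: toluene, reflux, water separator
Reagents that add atoms: none
Why: Dehydrative condensation of a boronic acid with the 1,8-diamine gives the B(dan) amide, which masks the Lewis acidity of boron and supplies the N–H hydrogen-bond donors used in step 7.

Step 7
Reactants: 8 (2S)-1-[4-(benzyloxy)-2,6-dihydroxy-3-(hydroxymethyl)phenyl]-2-methylbutan-1-one; 11 2-(2-methylprop-1-en-1-yl)-2,3-dihydro-1H-naphtho[1,8-de][1,3,2]diazaborinine
Product: 13 (2S)-1-[(3S)-5-(benzyloxy)-7-hydroxy-2,2-dimethyl-3-(1H-naphtho[1,8-de][1,3,2]diazaborinin-2(3H)-yl)-3,4-dihydro-2H-chromen-8-yl]-2-methylbutan-1-one, via ortho-quinone methide 12 (not isolated)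
Conditions: TRIP [3,3'-bis(2,4,6-triisopropylphenyl)-1,1'-binaphthyl-2,2'-diyl hydrogen phosphate] (10 mol %, using the enantiomer that gives the (3S) adduct), 11 (3 equiv), 5 Å molecular sieves, toluene–CH2Cl2, −20 °C → rt, slow addition of 8
Reagents that add atoms: none
Why: Proposed new method: the phosphoric acid dehydrates salicyl alcohol 8 to the hydrogen-bonded ortho-quinone methide 12, whose exocyclic CH2 is attacked by the boron-bearing CH carbon of 11 while positive charge builds at the CMe2 carbon (tertiary and stabilised by hyperconjugation with the C–B bond) and is quenched by the quinone methide oxygen, an asynchronous inverse-electron-demand oxa-[4+2] cycloaddition in which boron stays on carbon. The closest known reaction types are the chiral-phosphoric-acid-catalysed [4+2] cycloadditions of ortho-quinone methides from ortho-hydroxybenzyl alcohols with enamides, vinylindoles and styrenes, and the hetero-Diels–Alder reactions of acylphloroglucinol quinone methides with trisubstituted alkenes that place oxygen on the more substituted carbon; an alkenylboron 2π partner is new. The dihydropyran ring closes as the six-membered ring of this [4+2] cycloaddition, the C–C bond leading and the C–O bond following. The one new stereocentre (boron-bearing C-3, S) should be set by the catalyst, whose P=O accepts a hydrogen bond from an N–H of the B(dan) group while its P–OH binds the quinone methide oxygen so that one alkene face is presented; any (3R) material is a diastereomer and removable. The step needs regioselectivity (secured by the gem-dimethyl terminus), closure through the oxygen next to the acyl group only (secured by the benzyl ether on the other flanking oxygen), retention of boron instead of Petasis-type alkenyl transfer (secured by the non-Lewis-acidic B(dan) group) and suppression of Friedel–Crafts self-alkylation at the free aromatic CH (excess 11, slow addition of 8).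

Step 8
Reactants: 13 (2S)-1-[(3S)-5-(benzyloxy)-7-hydroxy-2,2-dimethyl-3-(1H-naphtho[1,8-de][1,3,2]diazaborinin-2(3H)-yl)-3,4-dihydro-2H-chromen-8-yl]-2-methylbutan-1-one
Product: 15 (2S)-1-[(3S)-5-(benzyloxy)-3,7-dihydroxy-2,2-dimethyl-3,4-dihydro-2H-chromen-8-yl]-2-methylbutan-1-one, via chroman-3-ylboronic acid 14 (not isolated)
Conditions: 5 M HCl aq., THF, rt, filter; NaOH aq. to pH 8–9; NaBO3·4H2O, THF–H2O, 0 °C → rt
Reagents that add atoms: sodium perborate tetrahydrate (NaBO3·4H2O), [Na+].[Na+].O[B-]1(O)OO[B-](O)(O)OO1
Why: Acid hydrolysis of the B(dan) group and perborate oxidation of the boronic acid (1,2-shift of carbon from boron to oxygen with retention) should turn the (S) C–B centre into the (S) carbinol under conditions too mild for Dakin-type attack on the ortho-hydroxyaryl ketone.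

Step 9
Reactants: 15 (2S)-1-[(3S)-5-(benzyloxy)-3,7-dihydroxy-2,2-dimethyl-3,4-dihydro-2H-chromen-8-yl]-2-methylbutan-1-one
Product: 16 (2S)-1-[(3S)-3,5,7-trihydroxy-2,2-dimethyl-3,4-dihydro-2H-chromen-8-yl]-2-methylbutan-1-one
Conditions: H2 (1 atm), Pd/C (10 wt %), EtOAc–EtOH, rt
Reagents that add atoms: none
Why: Hydrogenolysis of the aryl benzyl ether over Pd/C should leave the chelated aryl ketone, the secondary alcohol and both stereocentres untouched.

Step 10
Reactants: 17 methyl 3-oxopentanoate; 18 N-methoxy-N-methylpropanamide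
Product: 19 methyl 4-methyl-3,5-dioxoheptanoate
Conditions: LiN(iPr)2 (2.2 equiv), THF, −78 → 0 °C; then 18, −78 °C → rt; 1 M HCl
Reagents that add atoms: none
Why: Claisen-type acylation of the β-keto ester dianion occurs at the more basic γ-carbanion, and the stable tetrahedral chelate of the Weinreb amide prevents over-addition.

Step 11
Reactants: 19 methyl 4-methyl-3,5-dioxoheptanoate
Product: 20 6-ethyl-4-hydroxy-5-methyl-2H-pyran-2-one
Conditions: DBU (1.2 equiv), toluene, reflux; acidic work-up
Reagents that add atoms: none
Why: Base-mediated enol-lactonisation (attack of the C-5 enolate oxygen on the ester with loss of methanol) should give the aromatic 4-hydroxy-2-pyranone.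

Step 12
Reactants: 20 6-ethyl-4-hydroxy-5-methyl-2H-pyran-2-one; 16 (2S)-1-[(3S)-3,5,7-trihydroxy-2,2-dimethyl-3,4-dihydro-2H-chromen-8-yl]-2-methylbutan-1-one
Product: 23 6-ethyl-4-hydroxy-5-methyl-3-{[(3S)-3,5,7-trihydroxy-2,2-dimethyl-8-[(2S)-2-methylbutanoyl]-3,4-dihydro-2H-chromen-6-yl]methyl}-2H-pyran-2-one (CNP0361212.1), via pyranone Mannich base 21 (not isolated), via pyranone methide 22 (not isolated)
Conditions: 20, Eschenmoser's salt (1.0 equiv), MeCN, rt; then 16 (1.0 equiv), 60 °C
Reagents that add atoms: Eschenmoser's salt (N,N-dimethylmethyleneiminium iodide), C=[N+](C)C.[I-]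
Why: Mannich reaction at the nucleophilic pyranone C-3, thermal loss of dimethylamine to the 3-methylidene-pyran-2,4-dione and Friedel–Crafts-type conjugate addition of the only free aromatic carbon of 16 (C-6, between two hydroxy groups) should form the methylene bridge without touching a stereocentre.

**Compound list**

1 | (S)-2-methylbutanoic acid | CC[C@H](C)C(=O)O | starting material
2 | (S)-2-methylbutanoyl chloride | CC[C@H](C)C(=O)Cl | intermediate
3 | phloroglucinol (benzene-1,3,5-triol) | Oc1cc(O)cc(O)c1 | starting material
4 | (2S)-2-methyl-1-(2,4,6-trihydroxyphenyl)butan-1-one | CC[C@H](C)C(=O)c1c(O)cc(O)cc1O | intermediate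
5 | (2S)-1-[4-(benzyloxy)-2,6-dihydroxyphenyl]-2-methylbutan-1-one | CC[C@H](C)C(=O)c1c(O)cc(OCc2ccccc2)cc1O | intermediate
6 | N-{[6-(benzyloxy)-2,4-dihydroxy-3-[(2S)-2-methylbutanoyl]phenyl]methylidene}-N-methylmethanaminium chloride (aryl iminium chloride) | CC[C@H](C)C(=O)c1c(O)cc(OCc2ccccc2)c(C=[N+](C)C)c1O.[Cl-] | intermediate (not isolated)
7 | 6-(benzyloxy)-2,4-dihydroxy-3-[(2S)-2-methylbutanoyl]benzaldehyde | CC[C@H](C)C(=O)c1c(O)cc(OCc2ccccc2)c(C=O)c1O | intermediate
8 | (2S)-1-[4-(benzyloxy)-2,6-dihydroxy-3-(hydroxymethyl)phenyl]-2-methylbutan-1-one | CC[C@H](C)C(=O)c1c(O)cc(OCc2ccccc2)c(CO)c1O | intermediate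
9 | (2-methylprop-1-en-1-yl)boronic acid | CC(C)=CB(O)O | starting material
10 | naphthalene-1,8-diamine | Nc1cccc2cccc(N)c12 | starting material
11 | 2-(2-methylprop-1-en-1-yl)-2,3-dihydro-1H-naphtho[1,8-de][1,3,2]diazaborinine | CC(C)=CB1Nc2cccc3cccc(N1)c23 | intermediate
12 | 3-(benzyloxy)-5-hydroxy-2-methylidene-6-[(2S)-2-methylbutanoyl]cyclohexa-3,5-dien-1-one (ortho-quinone methide) | CC[C@H](C)C(=O)C1=C(O)C=C(OCc2ccccc2)C(=C)C1=O | intermediate (not isolated)
13 | (2S)-1-[(3S)-5-(benzyloxy)-7-hydroxy-2,2-dimethyl-3-(1H-naphtho[1,8-de][1,3,2]diazaborinin-2(3H)-yl)-3,4-dihydro-2H-chromen-8-yl]-2-methylbutan-1-one | CC[C@H](C)C(=O)c1c(O)cc(OCc2ccccc2)c2c1OC(C)(C)[C@@H](B3Nc4cccc5cccc(N3)c45)C2 | intermediate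
14 | [(3S)-5-(benzyloxy)-7-hydroxy-2,2-dimethyl-8-[(2S)-2-methylbutanoyl]-3,4-dihydro-2H-chromen-3-yl]boronic acid | CC[C@H](C)C(=O)c1c(O)cc(OCc2ccccc2)c2c1OC(C)(C)[C@@H](B(O)O)C2 | intermediate (not isolated)
15 | (2S)-1-[(3S)-5-(benzyloxy)-3,7-dihydroxy-2,2-dimethyl-3,4-dihydro-2H-chromen-8-yl]-2-methylbutan-1-one | CC[C@H](C)C(=O)c1c(O)cc(OCc2ccccc2)c2c1OC(C)(C)[C@@H](O)C2 | intermediate
16 | (2S)-1-[(3S)-3,5,7-trihydroxy-2,2-dimethyl-3,4-dihydro-2H-chromen-8-yl]-2-methylbutan-1-one | CC[C@H](C)C(=O)c1c(O)cc(O)c2c1OC(C)(C)[C@@H](O)C2 | intermediate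
17 | methyl 3-oxopentanoate | CCC(=O)CC(=O)OC | starting material
18 | N-methoxy-N-methylpropanamide | CCC(=O)N(C)OC | starting material
19 | methyl 4-methyl-3,5-dioxoheptanoate | CCC(=O)C(C)C(=O)CC(=O)OC | intermediate
20 | 6-ethyl-4-hydroxy-5-methyl-2H-pyran-2-one | CCc1oc(=O)cc(O)c1C | intermediate
21 | 3-[(dimethylamino)methyl]-6-ethyl-4-hydroxy-5-methyl-2H-pyran-2-one (formed as its hydroiodide) | CCc1oc(=O)c(CN(C)C)c(O)c1C | intermediate (not isolated)
22 | 6-ethyl-5-methyl-3-methylidene-2H-pyran-2,4(3H)-dione | CCC1=C(C)C(=O)C(=C)C(=O)O1 | intermediate (not isolated)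
23 | 6-ethyl-4-hydroxy-5-methyl-3-{[(3S)-3,5,7-trihydroxy-2,2-dimethyl-8-[(2S)-2-methylbutanoyl]-3,4-dihydro-2H-chromen-6-yl]methyl}-2H-pyran-2-one | CCc1oc(=O)c(Cc2c(O)c3c(c(C(=O)[C@@H](C)CC)c2O)OC(C)(C)[C@@H](O)C3)c(O)c1C | target

**Count and risks**

Total step count: 12. Longest linear sequence: 9 steps (steps 1, 2, 3, 4, 5, 7, 8, 9, 12).

Steps most likely to fail:

1. Step 7 (proposed new method). The alkenyl group may transfer to the quinone methide with loss of boron, or protodeboronate, instead of cycloadding; the quinone methide may alkylate the free aromatic CH of another molecule; facial selectivity may be poor. Fallback with known chemistry, setting out from aldehyde 7 and returning at 16: 7 is heated with boronic acid 9 and dibenzylamine (dioxane, 90 °C). Petasis borono-Mannich alkenyl transfer, loss of the amine and oxa-6π electrocyclisation of the vinyl quinone methide make the same two bonds and should give (2S)-1-[5-(benzyloxy)-7-hydroxy-2,2-dimethyl-2H-chromen-8-yl]-2-methylbutan-1-one F1. Jacobsen–Katsuki epoxidation of this cis-alkene ((S,S)-(salen)MnCl, mCPBA, N-methylmorpholine N-oxide, CH2Cl2, −78 °C) should give, as is usual for 2,2-dimethylchromenes with this catalyst enantiomer, (2S)-1-[(3S,4S)-5-(benzyloxy)-3,4-epoxy-7-hydroxy-2,2-dimethyl-3,4-dihydro-2H-chromen-8-yl]-2-methylbutan-1-one F2. Hydrogenation (H2, Pd/C, EtOAc) then cleaves the benzylic C-4–O bond of the epoxide and the benzyl ether together and gives 16.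

2. Step 5. The benzylic position may be over-reduced to a methyl group through quinone methide formation while hydride is present, and the salicyl alcohol may self-condense during isolation. Fallback, setting out from 5 and returning at 8: 5 is heated with PhB(OH)2 and paraformaldehyde (cat. propanoic acid, toluene, reflux, water separator). This boron-templated, ortho-specific hydroxymethylation should give (2S)-1-[5-(benzyloxy)-7-hydroxy-2-phenyl-4H-1,3,2-benzodioxaborin-8-yl]-2-methylbutan-1-one F3, a stable masked salicyl alcohol made without any hydride. Exchange of boron with propane-1,3-diol (THF, rt) frees 8 directly before step 7.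

3. Step 12. The pyranone methide may couple with unreacted pyranone to the methylene-bis-pyranone, and the methylene bridge may exchange between partners. Fallback, setting out from 16 and returning at 23: the roles are reversed. 16 is aminomethylated at its only free aromatic carbon (Eschenmoser's salt, MeCN, rt) to (2S)-1-[(3S)-6-[(dimethylamino)methyl]-3,5,7-trihydroxy-2,2-dimethyl-3,4-dihydro-2H-chromen-8-yl]-2-methylbutan-1-one F4, which is isolated and heated with pyranone 20 (dioxane, 80 °C). The arene-derived quinone methide is then the electrophile and pyranone C-3 the nucleophile, so a pyranone methide that could dimerise is never formed.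

**Further compounds**

F1 | step 7 | (2S)-1-[5-(benzyloxy)-7-hydroxy-2,2-dimethyl-2H-chromen-8-yl]-2-methylbutan-1-one | CC[C@H](C)C(=O)c1c(O)cc(OCc2ccccc2)c2c1OC(C)(C)C=C2
F2 | step 7 | (2S)-1-[(3S,4S)-5-(benzyloxy)-3,4-epoxy-7-hydroxy-2,2-dimethyl-3,4-dihydro-2H-chromen-8-yl]-2-methylbutan-1-one | CC[C@H](C)C(=O)c1c(O)cc(OCc2ccccc2)c2c1OC(C)(C)[C@H]3O[C@@H]23
F3 | step 5 | (2S)-1-[5-(benzyloxy)-7-hydroxy-2-phenyl-4H-1,3,2-benzodioxaborin-8-yl]-2-methylbutan-1-one | CC[C@H](C)C(=O)c1c(O)cc(OCc2ccccc2)c2c1OB(c3ccccc3)OC2
F4 | step 12 | (2S)-1-[(3S)-6-[(dimethylamino)methyl]-3,5,7-trihydroxy-2,2-dimethyl-3,4-dihydro-2H-chromen-8-yl]-2-methylbutan-1-one | CC[C@H](C)C(=O)c1c(O)c(CN(C)C)c(O)c2c1OC(C)(C)[C@@H](O)C2
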